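Labels: ring O1–O2–C3(CH2CO2Me)–C4(Et)–C5–C6(Et, chain); chain carbons C1'–C8' are counted from C6.
Cuts (retro): a helper carbonyl is put on C2'; then the exocyclic C6–C1' bond is cut (ring cation + enol silane); the ring half is cut at O2–C3 (SN2), C6–OO (ozonolysis in MeOH), C2–C3/C3–O (ketene–aldehyde [2+2]) and C4–C5 (auxiliary alkylation); the chain half at C3'–C4' (Claisen).
Forward: chain methyl ketone → enol silane; separately alkylation → aldehyde → β-lactone → hydroperoxy ketal → 1,2-dioxane (closed at O2–C3); the halves are joined at C6 and the C2' carbonyl is then deleted.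
Enabling feature: C6 is the ring carbon bonded to peroxide oxygen O1 of the 1,2-dioxane; as a ketal it ionises to an O1-stabilised ring carbenium ion whose two faces are differentiated by the cis groups on C3 and C4.
Stereochemistry: C4 from an Evans alkylation; C3 from a catalyst-controlled cyclocondensation, inverted in the ring closure; C6 from axial attack trans to the C3/C4 groups; C4' and the E-alkene from a Sharpless kinetic resolution plus chair-Claisen chirality transfer.

Key step: step 12

Remark: 2-(bromomethyl)but-1-ene (14) is taken as a catalogue reagent (otherwise two steps from 2-ethylacrolein), and the ketal carbon C6 of 23–25 is carried as an epimer mixture because it is ionised in step 12.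

Step 1
Reactants: 1 (E)-pent-2-enal; 2 ethylmagnesium bromide
Product: 3 rac-(E)-hept-4-en-3-ol
Conditions: THF, −78 → 0 °C; aq. NH4Cl
Reagents that add atoms: none
Why: 1,2-Grignard addition to the enal should give the racemic secondary allylic alcohol with the E-alkene untouched.

Step 2
Reactants: 3 rac-(E)-hept-4-en-3-ol
Product: 4 (3R,4E)-hept-4-en-3-ol
Conditions: Ti(OiPr)4 (10 mol %), L-(+)-DIPT (15 mol %), t-BuOOH (0.6 equiv), 4 Å MS, CH2Cl2, −20 °C
Reagents that add atoms: none
Why: Sharpless kinetic resolution: with L-(+)-tartrate the (S)-alcohol should be epoxidised much faster, so the (R)-alcohol should be recovered in high enantiomeric purity.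

Step 3
Reactants: 4 (3R,4E)-hept-4-en-3-ol; 5 2-methoxypropene
Product: 8 (4R,5E)-4-ethyloct-5-en-2-one, via mixed ketal 6 (not isolated), via allyl isopropenyl ether 7 (not isolated)
Conditions: 2-methoxypropene (excess), cat. propionic acid, toluene, sealed tube, 130 °C
Reagents that add atoms: none
Why: Claisen rearrangement (ketone variant through the isopropenyl ether, Saucy–Marbet type): a chair transition state with the carbinol ethyl equatorial should transfer the C–O chirality suprafacially to the new C–C bond, which sets the (R)-ethyl-branched centre and the E-alkene in one event.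

Step 4
Reactants: 8 (4R,5E)-4-ethyloct-5-en-2-one
Product: 10 trimethyl{[(4R,5E)-4-ethylocta-1,5-dien-2-yl]oxy}silane, via lithium enolate 9 (not isolated)
Conditions: LDA, THF, −78 °C; then TMSCl, −78 → 0 °C; pentane, filtration (used crude)
Reagents that add atoms: chlorotrimethylsilane, C[Si](C)(C)Cl
Why: kinetic enolisation at the unhindered methyl group followed by O-silylation should give the terminal silyl enol ether, with the β-stereocentre and the alkene untouched.

Step 5
Reactants: 11 (4R)-4-benzyl-1,3-oxazolidin-2-one; 12 butanoyl chloride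
Product: 13 (4R)-4-benzyl-3-butanoyl-1,3-oxazolidin-2-one
Conditions: Et3N, DMAP (cat.), CH2Cl2, 0 °C → rt
Reagents that add atoms: none
Why: DMAP-catalysed N-acylation of the oxazolidinone installs the auxiliary for the next step.

Step 6
Reactants: 13 (4R)-4-benzyl-3-butanoyl-1,3-oxazolidin-2-one; 14 2-(bromomethyl)but-1-ene
Product: 16 (4R)-4-benzyl-3-[(2S)-2-ethyl-4-methylidenehexanoyl]-1,3-oxazolidin-2-one, via sodium enolate 15 (not isolated)
Conditions: NaHMDS, THF, −78 °C; then 14, −78 → −40 °C
Reagents that add atoms: none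
Why: Evans alkylation: the chelated Z-enolate should be alkylated by the allylic bromide on the face opposite the benzyl group, which sets the future C4 as (S).

Step 7
Reactants: 16 (4R)-4-benzyl-3-[(2S)-2-ethyl-4-methylidenehexanoyl]-1,3-oxazolidin-2-one
Product: 17 (2S)-2-ethyl-4-methylidenehexan-1-ol
Conditions: LiBH4, H2O (1 equiv), Et2O, 0 °C
Reagents that add atoms: none
Why: reductive cleavage of the imide should release the primary alcohol without touching the α-centre and return the auxiliary.

Step 8
Reactants: 17 (2S)-2-ethyl-4-methylidenehexan-1-ol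
Product: 18 (2S)-2-ethyl-4-methylidenehexanal
Conditions: Dess–Martin periodinane, CH2Cl2, 0 °C → rt (used at once)
Reagents that add atoms: none
Why: Dess–Martin oxidation is mild enough to give the α-branched aldehyde without epimerisation or alkene migration.

Step 9
Reactants: 18 (2S)-2-ethyl-4-methylidenehexanal; 19 acetyl bromide
Product: 21 (4R)-4-[(3S)-5-methylideneheptan-3-yl]oxetan-2-one, via ketene 20 (not isolated)
Conditions: iPr2NEt, chiral Al(III) bis(sulfonamide)–triamine catalyst (10–15 mol %, the antipode that adds to the Re face of the aldehyde), CH2Cl2, −50 °C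
Reagents that add atoms: none
Why: catalytic asymmetric acyl halide–aldehyde cyclocondensation (ketene–aldehyde [2+2]): Re-face addition of ketene should set the lactone carbon as (R) under catalyst control, the two α-substituents of the aldehyde being too similar in size to exert a strong bias of their own.

Step 10
Reactants: 21 (4R)-4-[(3S)-5-methylideneheptan-3-yl]oxetan-2-one
Product: 23 (4R)-4-[(3S)-5-hydroperoxy-5-methoxyheptan-3-yl]oxetan-2-one, via carbonyl oxide 22 (not isolated)
Conditions: O3, CH2Cl2/MeOH, −78 °C; N2 purge, concentration below 0 °C, no reductant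
Reagents that add atoms: ozone, [O-][O+]=O; methanol, CO
Why: Criegee ozonolysis with methanol trapping: the 1,1-disubstituted alkene should fragment to the ketone oxide and formaldehyde, and methanol should add to the ketone oxide to give the hydroperoxy methyl ketal (new centre unselective and later ionised), the β-lactone being inert under these neutral cold conditions.

Step 11
Reactants: 23 (4R)-4-[(3S)-5-hydroperoxy-5-methoxyheptan-3-yl]oxetan-2-one
Product: 25 methyl 2-[(3S,4S)-4,6-diethyl-6-methoxy-1,2-dioxan-3-yl]acetate, via caesium carboxylate 24 (not isolated)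
Conditions: Cs2CO3 (1.1 equiv), DMF, 0 °C → rt; then MeI
Reagents that add atoms: iodomethane, CI
Why: Proposed new method: Cs2CO3 deprotonates the hydroperoxy ketal (pKa about 12) and the peroxy anion, held five atoms from the lactone C4, should open the strained ring by 6-exo-tet SN2 attack at the alkyl–oxygen carbon with inversion (carboxylate leaving group; acyl attack would need an eight-membered ring), which turns the (R)-lactone carbon into C3 (S), cis to the C4 ethyl group, after which the caesium carboxylate is O-methylated in the same flask; the closest known reaction types are the 6-exo cyclisation of hydroperoxy ketal anions onto secondary sulfonates and the alkyl–oxygen opening of β-lactones by intramolecular oxygen nucleophiles and by soft external nucleophiles.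

Step 12
Reactants: 25 methyl 2-[(3S,4S)-4,6-diethyl-6-methoxy-1,2-dioxan-3-yl]acetate; 10 trimethyl{[(4R,5E)-4-ethylocta-1,5-dien-2-yl]oxy}silane
Product: 27 methyl 2-[(3S,4S,6R)-4,6-diethyl-6-[(4R,5E)-4-ethyl-2-oxooct-5-en-1-yl]-1,2-dioxan-3-yl]acetate, via peroxycarbenium ion 26 (not isolated)
Conditions: 10 (2 equiv), TiCl4 (1.1 equiv), CH2Cl2, −78 °C; aq. NaHCO3
Reagents that add atoms: none
Why: TiCl4 binds the more basic methoxy oxygen of 25 and ionises the exocyclic C6–OMe bond to the cyclic peroxycarbenium ion 26 (C6=O1+ inside the 1,2-dioxane), which is captured at C6 by the terminal CH2 of enol silane 10, and loss of Me3SiCl then gives the β-peroxy ketone. The closest known reaction type is the Lewis-acid-mediated coupling of monoperoxyketals and 3-alkoxy-1,2-dioxolanes/dioxanes with silyl enol ethers, silyl ketene acetals and allylsilanes (Mukaiyama-type addition to a peroxycarbenium ion). No ring is closed: the dioxane made in step 11 is carried through intact, endocyclic C6–O1 cleavage being reversible whereas loss of methoxide is not. The new quaternary centre C6 is set by the ring: in the half-chair cation the nucleophile should attack axially through a chair-like transition state on the face opposite the cis C3–CH2CO2Me and C4–ethyl groups, because the other axial approach is syn-diaxial to the C4 ethyl, so the chain ends trans to both groups (6R here, 6S after step 14). The step needs exocyclic rather than ring ionisation (secured by the more basic ether oxygen and low temperature), this facial selectivity (secured by the 3,4-cis substitution) and C-attack at the unsubstituted enol carbon (secured by the kinetic terminal enol silane). Because the incoming carbon ends trans to the ring substituents, it is the long chain and not the ethyl group that must be delivered in this step.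

Step 13
Reactants: 27 methyl 2-[(3S,4S,6R)-4,6-diethyl-6-[(4R,5E)-4-ethyl-2-oxooct-5-en-1-yl]-1,2-dioxan-3-yl]acetate
Product: 28 methyl 2-[(3S,4S,6R)-4,6-diethyl-6-[(4R,5E)-4-ethyl-2-(2-tosylhydrazinylidene)oct-5-en-1-yl]-1,2-dioxan-3-yl]acetate
Conditions: TsNHNH2, cat. PPTS, EtOH, rt → 40 °C
Reagents that add atoms: 4-methylbenzenesulfonohydrazide, Cc1ccc(cc1)S(=O)(=O)NN
Why: condensation of the helper ketone to its tosylhydrazone under near-neutral conditions should leave the dialkyl peroxide, the ester and the alkene untouched.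

Step 14
Reactants: 28 methyl 2-[(3S,4S,6R)-4,6-diethyl-6-[(4R,5E)-4-ethyl-2-(2-tosylhydrazinylidene)oct-5-en-1-yl]-1,2-dioxan-3-yl]acetate
Product: 31 methyl 2-[(3S,4S,6S)-4,6-diethyl-6-[(4R,5E)-4-ethyloct-5-en-1-yl]-1,2-dioxan-3-yl]acetate, via N-boryl tosylhydrazide 29 (not isolated), via alkyldiazene 30 (not isolated)
Conditions: catecholborane, CHCl3, 0 °C → rt; then NaOAc·3H2O, 55 °C
Reagents that add atoms: none
Why: Caglioti-type deoxygenation: hydroboration of the C=N bond, acetate-induced loss of sulfinate and extrusion of N2 from the diazene should turn C2' into CH2 under conditions that do not reduce a dialkyl peroxide, an ester or an isolated alkene, and no stereocentre is touched.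

Compound list
1 | (E)-pent-2-enal | CC/C=C/C=O | starting material
2 | ethylmagnesium bromide | CC[Mg]Br | starting material
3 | rac-(E)-hept-4-en-3-ol | CC/C=C/C(O)CC | intermediate
4 | (3R,4E)-hept-4-en-3-ol | CC/C=C/[C@H](O)CC | intermediate
5 | 2-methoxypropene | COC(C)=C | starting material
6 | (3R,4E)-3-[(2-methoxypropan-2-yl)oxy]hept-4-ene (mixed ketal) | CC/C=C/[C@H](OC(C)(C)OC)CC | intermediate
7 | (3R,4E)-3-(prop-1-en-2-yloxy)hept-4-ene (allyl isopropenyl ether) | CC/C=C/[C@H](OC(C)=C)CC | intermediate
8 | (4R,5E)-4-ethyloct-5-en-2-one | CC/C=C/[C@H](CC)CC(C)=O | intermediate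
9 | lithium (4R,5E)-4-ethylocta-1,5-dien-2-olate | CC/C=C/[C@H](CC)CC(=C)[O-].[Li+] | intermediate
10 | trimethyl{[(4R,5E)-4-ethylocta-1,5-dien-2-yl]oxy}silane | CC/C=C/[C@H](CC)CC(=C)O[Si](C)(C)C | intermediate
11 | (4R)-4-benzyl-1,3-oxazolidin-2-one | O=C1N[C@H](Cc2ccccc2)CO1 | starting material
12 | butanoyl chloride | CCCC(Cl)=O | starting material
13 | (4R)-4-benzyl-3-butanoyl-1,3-oxazolidin-2-one | CCCC(=O)N1[C@H](Cc2ccccc2)COC1=O | intermediate
14 | 2-(bromomethyl)but-1-ene | CCC(=C)CBr | starting material
15 | sodium (Z)-enolate of 13 | CC/C=C(\[O-])N1[C@H](Cc2ccccc2)COC1=O.[Na+] | intermediate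
16 | (4R)-4-benzyl-3-[(2S)-2-ethyl-4-methylidenehexanoyl]-1,3-oxazolidin-2-one | CCC(=C)C[C@H](CC)C(=O)N1[C@H](Cc2ccccc2)COC1=O | intermediate
17 | (2S)-2-ethyl-4-methylidenehexan-1-ol | CCC(=C)C[C@H](CC)CO | intermediate
18 | (2S)-2-ethyl-4-methylidenehexanal | CCC(=C)C[C@H](CC)C=O | intermediate
19 | acetyl bromide | CC(Br)=O | starting material
20 | ketene | C=C=O | intermediate
21 | (4R)-4-[(3S)-5-methylideneheptan-3-yl]oxetan-2-one | CCC(=C)C[C@H](CC)[C@H]1CC(=O)O1 | intermediate
22 | carbonyl oxide of 21 (ketone oxide at the former alkene carbon) | CCC(=[O+][O-])C[C@H](CC)[C@H]1CC(=O)O1 | intermediate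
23 | (4R)-4-[(3S)-5-hydroperoxy-5-methoxyheptan-3-yl]oxetan-2-one (ketal epimers) | CCC(OC)(OO)C[C@H](CC)[C@H]1CC(=O)O1 | intermediate
24 | caesium 2-[(3S,4S)-4,6-diethyl-6-methoxy-1,2-dioxan-3-yl]acetate | CCC1(OC)C[C@H](CC)[C@H](CC(=O)[O-])OO1.[Cs+] | intermediate
25 | methyl 2-[(3S,4S)-4,6-diethyl-6-methoxy-1,2-dioxan-3-yl]acetate (C6 epimers) | CCC1(OC)C[C@H](CC)[C@H](CC(=O)OC)OO1 | intermediate
26 | (4S,5S)-3,5-diethyl-6-(2-methoxy-2-oxoethyl)-1,2-dioxan-3-ylium (peroxycarbenium ion) tetrachloro(methoxy)titanate | CC[C+]1C[C@H](CC)[C@H](CC(=O)OC)OO1.CO[Ti-](Cl)(Cl)(Cl)Cl | intermediate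
27 | methyl 2-[(3S,4S,6R)-4,6-diethyl-6-[(4R,5E)-4-ethyl-2-oxooct-5-en-1-yl]-1,2-dioxan-3-yl]acetate | CC/C=C/[C@H](CC)CC(=O)C[C@@]1(CC)C[C@H](CC)[C@H](CC(=O)OC)OO1 | intermediate
28 | methyl 2-[(3S,4S,6R)-4,6-diethyl-6-[(4R,5E)-4-ethyl-2-(2-tosylhydrazinylidene)oct-5-en-1-yl]-1,2-dioxan-3-yl]acetate | CC/C=C/[C@H](CC)CC(=NNS(=O)(=O)c1ccc(C)cc1)C[C@@]1(CC)C[C@H](CC)[C@H](CC(=O)OC)OO1 | intermediate
29 | N-boryl tosylhydrazide: methyl 2-[(3S,4S,6R)-6-{(4R,5E)-2-[1-(1,3,2-benzodioxaborol-2-yl)-2-tosylhydrazinyl]-4-ethyloct-5-en-1-yl}-4,6-diethyl-1,2-dioxan-3-yl]acetate | CC/C=C/[C@H](CC)CC(N(NS(=O)(=O)c1ccc(C)cc1)B1Oc2ccccc2O1)C[C@@]1(CC)C[C@H](CC)[C@H](CC(=O)OC)OO1 | intermediate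
30 | alkyldiazene: methyl 2-[(3S,4S,6R)-6-[(4R,5E)-2-diazenyl-4-ethyloct-5-en-1-yl]-4,6-diethyl-1,2-dioxan-3-yl]acetate | CC/C=C/[C@H](CC)CC(N=N)C[C@@]1(CC)C[C@H](CC)[C@H](CC(=O)OC)OO1 | intermediate
31 | methyl 2-[(3S,4S,6S)-4,6-diethyl-6-[(4R,5E)-4-ethyloct-5-en-1-yl]-1,2-dioxan-3-yl]acetate | CC/C=C/[C@H](CC)CCC[C@@]1(CC)C[C@H](CC)[C@H](CC(=O)OC)OO1 | target

Total step count: 14. Longest linear sequence: 10 steps (steps 5–14); the chain branch (steps 1–4) joins at step 12.

Steps most likely to fail

1. Step 11 (Proposed new method). What may go wrong: the peroxy anion may not open the β-lactone at the β-branched alkyl carbon, so that base-induced decomposition of the hydroperoxy ketal or intermolecular acyl transfer takes over. Fallback with known chemistry, from 21 back to 25: the lactone is reduced with LiBH4 to (3R,4S)-4-ethyl-6-methylideneoctane-1,3-diol F1. The primary hydroxyl is silylated (TBSCl, imidazole) to the silyl ether F2 and the secondary one is mesylated (MsCl, Et3N) to the mesylate F3. Ozonolysis in CH2Cl2/MeOH gives the hydroperoxy ketal F4, which KOt-Bu/18-crown-6 should close by 6-exo SN2 displacement of the mesylate with inversion to the dioxane silyl ether F5. TBAF then gives the dioxane ethanol F6, TEMPO/PhI(OAc)2 in aqueous MeCN the dioxane acetic acid F7, and TMSCHN2 the ester 25.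

2. Step 12 (key step). What may go wrong: Lewis-acid-induced heterolysis of the ring (endocyclic C–O or O–O cleavage, Criegee-type fragmentation) may outrun C–C bond formation, or attack on the ring cation may show poor facial selectivity. Fallback, from 23 back to 27: the order of events is changed so that no cyclic peroxide is ionised. Compound 23 is silylated (Et3SiCl, imidazole) to the silyl peroxy ketal F8, which is coupled with 10 under catalytic TMSOTf (CH2Cl2, −78 °C, acyclic silyl peroxycarbenium ion) to the acyclic tertiary silyl peroxide F9 as an epimer mixture at the peroxide carbon. TBAF then unmasks the peroxide, which should close onto the β-lactone as in step 11, and MeI gives 27 together with its C6 epimer F10, to be separated by chromatography. The price is the loss of control at C6.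

3. Step 14 (with step 13). What may go wrong: cleavage of the O–O bond, base-induced β-elimination that opens the dioxane, or incomplete reduction at the hindered C2'. Fallback, from 27 to 31: radical deoxygenation replaces the hydrazone route. NaBH4 (MeOH, 0 °C) gives the alcohol F11 as C2' epimers, PhOC(S)Cl/pyridine/DMAP gives the phenyl thionocarbonate F12, and Bu3SnH/AIBN (benzene, 80 °C) should give 31 by Barton–McCombie reduction, since tin radicals add to the thiocarbonyl group far faster than they attack a dialkyl peroxide.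

Further compounds
F1 | step 11 | (3R,4S)-4-ethyl-6-methylideneoctane-1,3-diol | CCC(=C)C[C@H](CC)[C@H](O)CCO
F2 | step 11 | (3R,4S)-1-[(tert-butyldimethylsilyl)oxy]-4-ethyl-6-methylideneoctan-3-ol | CCC(=C)C[C@H](CC)[C@H](O)CCO[Si](C)(C)C(C)(C)C
F3 | step 11 | (3R,4S)-1-[(tert-butyldimethylsilyl)oxy]-4-ethyl-6-methylideneoctan-3-yl methanesulfonate | CCC(=C)C[C@H](CC)[C@H](OS(C)(=O)=O)CCO[Si](C)(C)C(C)(C)C
F4 | step 11 | (3R,4S)-1-[(tert-butyldimethylsilyl)oxy]-4-ethyl-6-hydroperoxy-6-methoxyoctan-3-yl methanesulfonate | CCC(OC)(OO)C[C@H](CC)[C@H](OS(C)(=O)=O)CCO[Si](C)(C)C(C)(C)C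
F5 | step 11 | tert-butyl{2-[(3S,4S)-4,6-diethyl-6-methoxy-1,2-dioxan-3-yl]ethoxy}dimethylsilane | CCC1(OC)C[C@H](CC)[C@H](CCO[Si](C)(C)C(C)(C)C)OO1
F6 | step 11 | 2-[(3S,4S)-4,6-diethyl-6-methoxy-1,2-dioxan-3-yl]ethan-1-ol | CCC1(OC)C[C@H](CC)[C@H](CCO)OO1
F7 | step 11 | 2-[(3S,4S)-4,6-diethyl-6-methoxy-1,2-dioxan-3-yl]acetic acid | CCC1(OC)C[C@H](CC)[C@H](CC(O)=O)OO1
F8 | step 12 | (4R)-4-[(3S)-5-methoxy-5-[(triethylsilyl)peroxy]heptan-3-yl]oxetan-2-one | CCC(OC)(OO[Si](CC)(CC)CC)C[C@H](CC)[C@H]1CC(=O)O1
F9 | step 12 | (4R)-4-[(3S,9R,10E)-5,9-diethyl-7-oxo-5-[(triethylsilyl)peroxy]tridec-10-en-3-yl]oxetan-2-one | CC/C=C/[C@H](CC)CC(=O)CC(CC)(OO[Si](CC)(CC)CC)C[C@H](CC)[C@H]1CC(=O)O1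
F10 | step 12 | methyl 2-[(3S,4S,6S)-4,6-diethyl-6-[(4R,5E)-4-ethyl-2-oxooct-5-en-1-yl]-1,2-dioxan-3-yl]acetate | CC/C=C/[C@H](CC)CC(=O)C[C@]1(CC)C[C@H](CC)[C@H](CC(=O)OC)OO1
F11 | step 14 | methyl 2-[(3S,4S,6R)-4,6-diethyl-6-[(4R,5E)-4-ethyl-2-hydroxyoct-5-en-1-yl]-1,2-dioxan-3-yl]acetate | CC/C=C/[C@H](CC)CC(O)C[C@@]1(CC)C[C@H](CC)[C@H](CC(=O)OC)OO1
F12 | step 14 | methyl 2-[(3S,4S,6R)-4,6-diethyl-6-[(4R,5E)-4-ethyl-2-(phenoxycarbonothioyloxy)oct-5-en-1-yl]-1,2-dioxan-3-yl]acetate | CC/C=C/[C@H](CC)CC(OC(=S)Oc1ccccc1)C[C@@]1(CC)C[C@H](CC)[C@H](CC(=O)OC)OO1
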